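Cuts (flavan numbering): first the C4–aryl bond to the acylphloroglucinol ring, giving a C4–OMe placeholder and free 1-(2,4,6-trihydroxyphenyl)dodecan-1-one. Next the pyran ring across C3–C4 and O1–C2, giving a salicylaldehyde-derived o-quinone methide and a 4-oxygenated styrene. Last the aryl–acyl bond, giving phloroglucinol and dodecanoyl chloride.
Enabling feature: on the resorcinol-derived ring the phenolic O1 sits on C8a next to C4a, so O1–C8a–C4a–C4 is a latent 1-oxadiene (o-quinone methide). The same O1 lone pair lets C4 ionise a second time, and C2–C3 with the p-oxygenated phenyl ring is a latent styrene.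
Forward order: the three benzene rings are bought. The pyran ring, the only ring made, arises in one catalytic asymmetric [4+2] step; the acylphloroglucinol is then joined at C4 by SN1 Friedel–Crafts exchange of OMe, and one deprotection finishes.
Stereochemistry: a confined chiral Brønsted acid sets C4(OMe), and the 2,4-cis closure relays this to C2 (S). The placeholder centre is then erased and rebuilt as 4R by attack anti to the C2 aryl group. This gives the 2,4-trans relation, which a direct, cis-selective cycloaddition of a C4-aryl quinone methide would not give.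
Helpers: OMe at C4 is placeholder and leaving group. Acetyl on O7 and O4' switches off arene nucleophilicity and styrene polymerisation and locks C2–O1 against ionisation. All helpers are gone in the target.
Key step: step 3

Assumption: the enantiomer of the catalyst is taken to be the one that delivers (2S,4S)-9. The sense of induction cannot be derived from precedent, but both antipodes are accessible.

Step 1
Reactants: 1 phloroglucinol; 2 dodecanoyl chloride
Product: 3 1-(2,4,6-trihydroxyphenyl)dodecan-1-one
Conditions: AlCl3 (4 equiv), CH2Cl2–MeNO2, 0 to 40 °C; ice/aq HCl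
Reagents that add atoms: none
Why: Friedel–Crafts C-acylation of a very electron-rich arene; the chelated aryl ketone formed is deactivated, so the reaction should stop after one acyl group, and no stereocentre is involved.

Step 2
Reactants: 4 2,4-dihydroxybenzaldehyde
Product: 5 4-formyl-3-hydroxyphenyl acetate
Conditions: Ac2O (1.0 equiv), pyridine, 0 °C
Reagents that add atoms: acetic anhydride CC(=O)OC(C)=O
Why: Selective O-acylation: the 2-OH is tied up in a hydrogen bond to the formyl group and is the poorer nucleophile, so one equivalent of anhydride should acetylate only the 4-OH.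

Step 3
Reactants: 5 4-formyl-3-hydroxyphenyl acetate; 6 4-acetoxystyrene
Product: 9 (2S,4S)-2-(4-acetoxyphenyl)-4-methoxychroman-7-yl acetate, via dimethyl acetal 7 (not isolated), via methoxy o-quinone methide 8 (not isolated)
Conditions: HC(OMe)3 (1.1 equiv), IDPi (BINOL-derived imidodiphosphorimidate, 5 mol %, used as whichever enantiomer delivers (2S,4S)-9), 5 Å MS, toluene, rt, then −20 °C, 6 (3 equiv) added slowly; 2,4-cis isomer separated by chromatography
Reagents that add atoms: trimethyl orthoformate COC(OC)OC
Why: Proposed new method: the acid turns 5 and the orthoformate into acetal 7, which loses methanol to the (E)-methoxy o-quinone methide 8, whose O-protonated form is an aryl oxocarbenium ion held to the chiral counter-anion by ion pairing and by the O1–H hydrogen bond; the CH2 end of styrene 6 adds to C4 while O1 collapses on the developing benzylic cation at C2, a strongly asynchronous inverse-electron-demand oxa-[4+2] cycloaddition. The closest known reaction types are the Lewis acid three-component chroman synthesis from salicylaldehydes, orthoformates and alkenes, the confined-acid asymmetric intramolecular [4+2] of alkoxy o-quinone methides made from salicylaldehydes, and the chiral N-triflylphosphoramide-catalysed intermolecular [4+2] of aryl o-quinone methides with styrenes, so that only the intermolecular asymmetric use of an alkoxy o-quinone methide is new. The pyran ring closes in the intermolecular [4+2] mode, O1–C8a–C4a–C4 plus C3–C2, with the C3–C4 bond ahead of the O1–C2 bond. C4 is controlled by the catalyst, which shields one face of the planar oxocarbenium carbon, and C2 by the endo, chair-like collapse that leaves methoxy and aryl groups both pseudo-equatorial (2,4-cis), so that 4S is relayed into 2S; the minor trans isomer would carry 2R and is therefore removed. Regioselectivity follows from polarity (nucleophilic CH2 to electrophilic C4, O1 to the benzylic carbon), and only O1 can close the ring because O7 is acetylated. The step needs activation of the acetal but not of the alkene, the arenes or the product, and the two acetoxy groups secure this: they keep the rings of 7 and 9 from acting as Friedel–Crafts nucleophiles, make 6 a poor monomer for cationic polymerisation and make the C4–OMe and C2–O1 bonds of 9 slow to ionise, so that C2 does not racemise.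

Step 4
Reactants: 9 (2S,4S)-2-(4-acetoxyphenyl)-4-methoxychroman-7-yl acetate; 3 1-(2,4,6-trihydroxyphenyl)dodecan-1-one
Product: 11 (2S,4R)-2-(4-acetoxyphenyl)-4-(3-dodecanoyl-2,4,6-trihydroxyphenyl)chroman-7-yl acetate, via flavan-4-yl cation 10 (not isolated)
Conditions: 3 (2.5 equiv), BF3·OEt2 (30 mol %), 1,4-dioxane–CH2Cl2, 0 °C to rt, Et3N quench
Reagents that add atoms: none
Why: SN1-type Friedel–Crafts benzylation as used for 4-arylflavans and proanthocyanidins: the Lewis acid ionises C4–OMe to cation 10 (stabilised by the O1 lone pair through C8a–C4a), one of the two equivalent free ring carbons of 3 attacks pseudo-axially on the face anti to the equatorial C2 aryl group and so sets 4R (2,4-trans) under kinetic control, while the electron-poor 4-acetoxyphenyl group keeps C2–O1 from ionising so that 2S is kept.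

Step 5
Reactants: 11 (2S,4R)-2-(4-acetoxyphenyl)-4-(3-dodecanoyl-2,4,6-trihydroxyphenyl)chroman-7-yl acetate
Product: 12 (+)-myristinin A
Conditions: NH4OAc, MeOH–H2O 4:1, rt, argon
Reagents that add atoms: none
Why: Neutral ammonium acetate-catalysed hydrolysis of the two phenyl acetates, chosen because neither acid nor a phenoxide-forming base is present, so that the freed 4'-hydroxyflavan cannot open to a p-quinone methide and both 2S and 4R should be kept.

Compound list
1 | phloroglucinol (benzene-1,3,5-triol) | Oc1cc(O)cc(O)c1 | starting material
2 | dodecanoyl chloride | CCCCCCCCCCCC(=O)Cl | starting material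
3 | 1-(2,4,6-trihydroxyphenyl)dodecan-1-one | CCCCCCCCCCCC(=O)c1c(O)cc(O)cc1O | intermediate
4 | 2,4-dihydroxybenzaldehyde | O=Cc1ccc(O)cc1O | starting material
5 | 4-formyl-3-hydroxyphenyl acetate | CC(=O)Oc1ccc(C=O)c(O)c1 | intermediate
6 | 4-acetoxystyrene (4-vinylphenyl acetate) | C=Cc1ccc(OC(C)=O)cc1 | starting material
7 | 4-(dimethoxymethyl)-3-hydroxyphenyl acetate | COC(OC)c1ccc(OC(C)=O)cc1O | intermediate
8 | (4E)-4-(methoxymethylidene)-3-oxocyclohexa-1,5-dien-1-yl acetate | CO/C=C1\C=CC(OC(C)=O)=CC1=O | intermediate
9 | (2S,4S)-2-(4-acetoxyphenyl)-4-methoxychroman-7-yl acetate (2,4-cis) | CO[C@H]1C[C@@H](c2ccc(OC(C)=O)cc2)Oc2cc(OC(C)=O)ccc21 | intermediate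
10 | (2S)-7-acetoxy-2-(4-acetoxyphenyl)chroman-4-ylium (flavan-4-yl cation) | [CH+]1C[C@@H](c2ccc(OC(C)=O)cc2)Oc2cc(OC(C)=O)ccc21 | intermediate
11 | (2S,4R)-2-(4-acetoxyphenyl)-4-(3-dodecanoyl-2,4,6-trihydroxyphenyl)chroman-7-yl acetate (2,4-trans) | CCCCCCCCCCCC(=O)c1c(O)cc(O)c([C@@H]2C[C@@H](c3ccc(OC(C)=O)cc3)Oc3cc(OC(C)=O)ccc32)c1O | intermediate
12 | (+)-myristinin A, 1-{2,4,6-trihydroxy-3-[(2S,4R)-7-hydroxy-2-(4-hydroxyphenyl)chroman-4-yl]phenyl}dodecan-1-one | CCCCCCCCCCCC(=O)c1c(O)cc(O)c([C@@H]2C[C@@H](c3ccc(O)cc3)Oc3cc(O)ccc32)c1O | target

Total step count: 5. Longest linear sequence: 4 steps (4 → 5 → 9 → 11 → 12).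

Steps most likely to fail

**Step 3 (Proposed new method).**
- Facial discrimination at C4 may be weak in the intermolecular addition.
- The C4-to-C2 relay may leak through unselective ring closure.
- The activated 7-acetate may undergo methanolysis during acetal formation.
- The styrene may oligomerise.
- The product may re-ionise at C4 with loss of methanol.

The fallback uses known chemistry only and takes the stereochemistry from a later kinetic resolution instead of from the cycloaddition. It sets out from 5 and 6 and comes back at 11. The achiral Lewis acid three-component chroman synthesis (HC(OMe)3, Sc(OTf)3 cat., CH2Cl2, via 7 and 8) gives racemic 2-(4-acetoxyphenyl)-4-methoxychroman-7-yl acetate F1. Sc(OTf)3 in wet MeCN exchanges OMe for OH to give racemic 2-(4-acetoxyphenyl)-4-hydroxychroman-7-yl acetate F2. Dess–Martin periodinane then gives racemic 7,4'-diacetoxyflavanone F3. Asymmetric transfer hydrogenation is run as a kinetic resolution (RuCl[(S,S)-TsDPEN](p-cymene), HCO2H–Et3N). It should reduce only the (S)-ketone, giving (2S,4S)-2-(4-acetoxyphenyl)-4-hydroxychroman-7-yl acetate F4. It should leave (R)-7,4'-diacetoxyflavanone F5, which is separated. F4 replaces 9 under the conditions of step 4, ionises to the same cation 10 and gives 11.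

**Step 4.**
- The kinetic anti attack may erode through reversible C4–aryl bond formation, with drift towards the 2,4-cis isomer.
- Cation 10 may eliminate to the flav-3-ene, whose allylic C2–O1 bond is labile.
- The triphenol may undergo O-alkylation and double C-alkylation.
- Reaction of the acyl-deactivated, poorly soluble nucleophile may be slow.

The fallback sets out from 3 and 9 and comes back at 11. Compound 3 is perbenzylated (BnBr, K2CO3, DMF, 60 °C) to 1-[2,4,6-tris(benzyloxy)phenyl]dodecan-1-one F6. Its ketone is twisted out of conjugation, so the ring stays nucleophilic, and it has no free OH. F6 and 9 are joined with TMSOTf in homogeneous CH2Cl2 at −40 °C via cation 10, the way perbenzylated flavan units are joined in procyanidin synthesis. This gives (2S,4R)-2-(4-acetoxyphenyl)-4-[2,4,6-tris(benzyloxy)-3-dodecanoylphenyl]chroman-7-yl acetate F7 under aprotic, strictly kinetic conditions. Hydrogenolysis of the three benzyl ethers of F7 (H2, Pd/C, EtOAc) gives 11.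

**Step 1.**
- O-acylation and a second C-acylation of phloroglucinol may compete.
- The amphiphilic product may be lost from the aluminium chelate on work-up.

The fallback sets out from 1 and comes back at 3 by a Houben–Hoesch reaction. Compound 1 with dodecanenitrile, ZnCl2 and dry HCl in Et2O at 0 °C gives 2-(1-iminododecyl)benzene-1,3,5-triol hydrochloride F8. The iminium group of F8 deactivates the ring against a second attack, and boiling water hydrolyses F8 to 3.

Further compounds
F1 | step 3 | racemic 2-(4-acetoxyphenyl)-4-methoxychroman-7-yl acetate | COC1CC(c2ccc(OC(C)=O)cc2)Oc2cc(OC(C)=O)ccc21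
F2 | step 3 | racemic 2-(4-acetoxyphenyl)-4-hydroxychroman-7-yl acetate | OC1CC(c2ccc(OC(C)=O)cc2)Oc2cc(OC(C)=O)ccc21
F3 | step 3 | racemic 7,4'-diacetoxyflavanone | O=C1CC(c2ccc(OC(C)=O)cc2)Oc2cc(OC(C)=O)ccc21
F4 | step 3 | (2S,4S)-2-(4-acetoxyphenyl)-4-hydroxychroman-7-yl acetate | O[C@H]1C[C@@H](c2ccc(OC(C)=O)cc2)Oc2cc(OC(C)=O)ccc21
F5 | step 3 | (R)-7,4'-diacetoxyflavanone | O=C1C[C@H](c2ccc(OC(C)=O)cc2)Oc2cc(OC(C)=O)ccc21
F6 | step 4 | 1-[2,4,6-tris(benzyloxy)phenyl]dodecan-1-one | CCCCCCCCCCCC(=O)c1c(OCc2ccccc2)cc(OCc2ccccc2)cc1OCc1ccccc1
F7 | step 4 | (2S,4R)-2-(4-acetoxyphenyl)-4-[2,4,6-tris(benzyloxy)-3-dodecanoylphenyl]chroman-7-yl acetate | CCCCCCCCCCCC(=O)c1c(OCc2ccccc2)cc(OCc2ccccc2)c([C@@H]2C[C@@H](c3ccc(OC(C)=O)cc3)Oc3cc(OC(C)=O)ccc32)c1OCc1ccccc1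
F8 | step 1 | 2-(1-iminododecyl)benzene-1,3,5-triol hydrochloride | CCCCCCCCCCCC(=N)c1c(O)cc(O)cc1O.Cl
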